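**Retrosynthetic overview**

1. The 3',5'-dimethoxycyclohexa-2',5'-dien-4'-one ring is cut at the single bond C9(spiro)–C2'H and at the opposite double bond C6'H=C5'(OMe). This is a formal [4+2] union of a C9-formyl benzocycloheptene (C9 and its CHO carbon, C6') with a four-carbon unit made from 1,3-dimethoxyacetone, run directly at the dienone oxidation level.
2. Enabling feature: C9 is benzylic and carries a carbon at the aldehyde oxidation level, so it can react as an enolate carbon. The C4'=O flanked by two methoxy-bearing carbons maps onto 1,3-dimethoxyacetone. The mirror plane of the dienone through C9 and C4' makes the spiro atom non-stereogenic, so the C9 configuration of the precursor does not matter.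
3. The C9 aldehyde comes from benzylic hydroformylation of a C8=C9 styrene. The seven-membered ring comes from ring-closing metathesis of an aryl dienyl ketone. C5 is set by a catalyst-controlled ketone reduction, then acetylated.
4. The dienyl ketone comes from an aryllithium and a Weinreb amide. The syn C6/C7 methyl pair is set by an Ireland–Claisen rearrangement with chirality transfer from (2S,3E)-pent-3-en-2-ol.
5. Ring order: trimethoxybenzene ring (purchased), then the seven-membered carbocycle (metathesis), then the dienone ring (key step, last).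

Key step: step 14

Remark on locants: in all benzo[7]annulene intermediates and in the target, C5 is the oxygen-bearing benzylic carbon, C6 and C7 carry the methyl groups, C8 is the CH2 group and C9 is the benzylic carbon that becomes the spiro atom. Primed locants belong to the six-membered ring (C1' = C9).
Assumption: compounds 1, 10 and 22 are taken as purchasable.

**Step 1**
Reactants: 1 (E)-pent-3-en-2-ol, racemic
Product: 2 (2S,3E)-pent-3-en-2-ol
Conditions: immobilised Candida antarctica lipase B, vinyl acetate (0.6 equiv), MTBE, 25 °C, run past half conversion; alcohol separated from the acetate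
Reagents that add atoms: none
Why: Lipase-catalysed kinetic resolution; by the empirical size rule for secondary alcohols the (R)-enantiomer should be acetylated, so the (S)-alcohol should be recovered in high enantiomeric purity once conversion passes one half.

**Step 2**
Reactants: 2 (2S,3E)-pent-3-en-2-ol
Product: 3 (2S,3E)-pent-3-en-2-yl propanoate
Conditions: EtCOCl, pyridine, CH2Cl2, 0 → 25 °C
Reagents that add atoms: propanoyl chloride, CCC(Cl)=O
Why: O-acylation of the secondary allylic alcohol; the C–O bond at the stereocentre is not touched, so the configuration is retained.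

**Step 3**
Reactants: 3 (2S,3E)-pent-3-en-2-yl propanoate
Product: 7 (2S,3R,4E)-2,3-dimethylhex-4-enoic acid, via lithium Z-enolate 4 (not isolated), via silyl ketene acetal 5 (not isolated), via trimethylsilyl ester 6 (not isolated)
Conditions: LiN(i-Pr)2, THF–DMPU (4:1), −78 °C; Me3SiCl; −78 → 25 °C; then 1 M HCl
Reagents that add atoms: none
Why: Ireland–Claisen rearrangement; the polar co-solvent should give the enolate with methyl cis to O–Li, and the chair transition state with the carbinol methyl equatorial passes the (S) C–O configuration to C3 (R), sets C2 (S, syn to the C3 methyl) from the enolate geometry and gives the E-alkene.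

**Step 4**
Reactants: 7 (2S,3R,4E)-2,3-dimethylhex-4-enoic acid
Product: 9 (2S,3R,4E)-N-methoxy-N,2,3-trimethylhex-4-enamide, via acyl imidazole 8 (not isolated)
Conditions: CDI, CH2Cl2, 25 °C; then MeNH(OMe)·HCl
Reagents that add atoms: N,O-dimethylhydroxylamine hydrochloride, CNOC.Cl
Why: Amide formation through the acyl imidazole (Weinreb amide synthesis); the near-neutral conditions should not epimerise C2.

**Step 5**
Reactants: 10 5-bromo-1,2,3-trimethoxybenzene
Product: 12 6-bromo-2,3,4-trimethoxybenzaldehyde, via α-chloro ether 11 (not isolated)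
Conditions: Cl2CHOMe, TiCl4, CH2Cl2, −10 → 0 °C; then ice–water
Reagents that add atoms: dichloromethyl methyl ether, COC(Cl)Cl; water, O
Why: Rieche formylation; the two free ring positions are equivalent and each is ortho and para to a methoxy group, so a single aldehyde should form.

**Step 6**
Reactants: 12 6-bromo-2,3,4-trimethoxybenzaldehyde
Product: 13 1-bromo-2-ethenyl-3,4,5-trimethoxybenzene
Conditions: Ph3PCH3Br, KOt-Bu, THF, 0 → 25 °C
Reagents that add atoms: methyltriphenylphosphonium bromide, C[P+](c1ccccc1)(c1ccccc1)c1ccccc1.[Br-]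
Why: Wittig methylenation of a non-enolisable aryl aldehyde.

**Step 7**
Reactants: 13 1-bromo-2-ethenyl-3,4,5-trimethoxybenzene; 9 (2S,3R,4E)-N-methoxy-N,2,3-trimethylhex-4-enamide
Product: 16 (2S,3R,4E)-1-(2-ethenyl-3,4,5-trimethoxyphenyl)-2,3-dimethylhex-4-en-1-one, via aryllithium 14 (not isolated), via lithium hemiaminal alkoxide 15 (not isolated)
Conditions: n-BuLi, THF, −78 °C, 15 min; then 9, −78 → 0 °C; aq NH4Cl
Reagents that add atoms: none
Why: Bromine–lithium exchange followed by Weinreb ketone synthesis; the chelated tetrahedral adduct 15 should persist until work-up, which prevents over-addition and keeps the α-stereocentre from enolising.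

**Step 8**
Reactants: 16 (2S,3R,4E)-1-(2-ethenyl-3,4,5-trimethoxyphenyl)-2,3-dimethylhex-4-en-1-one
Product: 17 (6S,7R)-1,2,3-trimethoxy-6,7-dimethyl-6,7-dihydro-5H-benzo[7]annulen-5-one
Conditions: second-generation Grubbs catalyst RuCl2(=CHPh)(H2IMes)(PCy3) (5 mol %), toluene, 80 °C
Reagents that add atoms: none
Why: Ring-closing metathesis of the styrene with the propenyl group should close the seven-membered ring as the cis C8=C9 alkene with loss of propene; the neutral conditions leave C6 and C7 untouched.

**Step 9**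
Reactants: 17 (6S,7R)-1,2,3-trimethoxy-6,7-dimethyl-6,7-dihydro-5H-benzo[7]annulen-5-one
Product: 19 (5R,6S,7R)-1,2,3-trimethoxy-6,7-dimethyl-6,7-dihydro-5H-benzo[7]annulen-5-ol, via catechol borate 18 (not isolated)
Conditions: (S)-2-methyl-CBS-oxazaborolidine (20 mol %), catecholborane, toluene, −78 → −40 °C; then MeOH, aq NaOH
Reagents that add atoms: none
Why: Corey–Bakshi–Shibata reduction; with the fused aryl ring as the large group the (S)-catalyst should deliver hydride to give the (5R)-carbinol (trans to the C6 methyl), and catecholborane at low temperature should not hydroborate the styrene.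

**Step 10**
Reactants: 19 (5R,6S,7R)-1,2,3-trimethoxy-6,7-dimethyl-6,7-dihydro-5H-benzo[7]annulen-5-ol
Product: 20 (5R,6S,7R)-1,2,3-trimethoxy-6,7-dimethyl-6,7-dihydro-5H-benzo[7]annulen-5-yl acetate
Conditions: Ac2O, Et3N, DMAP (cat.), CH2Cl2, 0 → 25 °C
Reagents that add atoms: acetic anhydride, CC(=O)OC(C)=O
Why: DMAP-catalysed O-acetylation; the C5–O bond is not broken, so the configuration is retained.

**Step 11**
Reactants: 20 (5R,6S,7R)-1,2,3-trimethoxy-6,7-dimethyl-6,7-dihydro-5H-benzo[7]annulen-5-yl acetate
Product: 21 (5R,6S,7R)-9-formyl-1,2,3-trimethoxy-6,7-dimethyl-6,7,8,9-tetrahydro-5H-benzo[7]annulen-5-yl acetate (both C9 epimers)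
Conditions: Rh(acac)(CO)2 (2 mol %), P(O-2,4-t-Bu2C6H3)3 (8 mol %), CO/H2 (1:1, 40 bar), toluene, 60 °C
Reagents that add atoms: carbon monoxide, [C-]#[O+]
Why: Rhodium-catalysed hydroformylation of a cyclic styrene; hydride addition should give the η3-benzylic rhodium alkyl and the C7 methyl shields C8, so CO should insert at C9, and the C9 epimer mixture is of no consequence because C9 becomes the non-stereogenic spiro atom.

**Step 12**
Reactants: 22 1,3-dimethoxypropan-2-one
Product: 23 sodium (1E)-2,4-dimethoxy-3-oxobut-1-en-1-olate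
Conditions: HCO2Et, NaH, Et2O (EtOH cat.), 0 → 25 °C
Reagents that add atoms: ethyl formate, CCOC=O; sodium hydride, [Na+].[H-]
Why: Crossed Claisen condensation (formylation) of a symmetrical ketone; the chelated sodium enolate of the formyl ketone should precipitate, which stops double formylation.

**Step 13**
Reactants: 23 sodium (1E)-2,4-dimethoxy-3-oxobut-1-en-1-olate
Product: 25 4-chloro-1,3-dimethoxybut-3-en-2-one (E/Z mixture), via enol chlorooxalate 24 (not isolated)
Conditions: (COCl)2, DMF (cat.), CH2Cl2, 0 → 25 °C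
Reagents that add atoms: oxalyl chloride, O=C(Cl)C(Cl)=O
Why: Conversion of a β-keto aldehyde enolate into the β-chlorovinyl ketone; O-acylation activates the enol carbon, and chloride adds and expels chlorooxalate, which fragments to CO and CO2.

**Step 14**
Reactants: 21 (5R,6S,7R)-9-formyl-1,2,3-trimethoxy-6,7-dimethyl-6,7,8,9-tetrahydro-5H-benzo[7]annulen-5-yl acetate; 25 4-chloro-1,3-dimethoxybut-3-en-2-one
Product: 28 (5R,6S,7R)-1,2,3,3',5'-pentamethoxy-6,7-dimethyl-4'-oxo-5,6,7,8-tetrahydrospiro[benzo[7]annulene-9,1'-cyclohexa[2,5]diene]-5-yl acetate (CNP0143674.1), via formyl enone 26 (not isolated), via aldol adduct 27 (not isolated)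
Conditions: Cs2CO3 (2.5 equiv), PhSH (10 mol %), 4 Å MS, MeCN, argon, 0 → 45 °C; 25 (1.5 equiv) added slowly
Reagents that add atoms: none
Why: Proposed new method: Cs2CO3 turns the benzylic aldehyde 21 into its tetrasubstituted enolate, which attacks C4 of chloroenone 25 through C9 and expels chloride (vinylic addition–elimination) to give 26 with the quaternary carbon in place, after which the methoxymethyl ketone enolate of 26 adds to the formyl group and E1cB loss of water from aldol 27 completes the dienone. The closest known reaction types are the Robinson spiroannulation of α-branched aldehydes with vinyl ketones and the C-alkenylation of enolates or enamines by β-chlorovinyl ketones; new is their merger at the dienone oxidation level with an α,α'-dimethoxy partner. The six-membered ring closes by a 6-(enolendo)-exo-trig aldol addition, which requires C9 and the ketone carbon to be cis on the enol ether double bond of 26; catalytic thiophenolate adds reversibly to that double bond, so both geometric isomers should drain through the cyclisable one. No stereocentre is created, because the spiro carbon lies on the mirror plane of the 3',5'-dimethoxydienone, so both C9 epimers of 21 converge, and C5, C6 and C7 bear no acidic hydrogen. The step needs C- over O-alkenylation, secured because O-alkenylation gives a vinylogous acyl enol ether that re-enters addition–elimination whereas C–C bond formation is irreversible, and a single aldol direction, secured because 26 has one enolisable carbon within reach of an aldehyde that has lost its α-hydrogen. Anhydrous carbonate in MeCN should leave the C5 acetate intact, and molecular sieves hold back the water that could deformylate 26.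

**Compound list**

1 | (E)-pent-3-en-2-ol, racemic | C/C=C/C(C)O | starting material
2 | (2S,3E)-pent-3-en-2-ol | C/C=C/[C@H](C)O | intermediate
3 | (2S,3E)-pent-3-en-2-yl propanoate | C/C=C/[C@H](C)OC(=O)CC | intermediate
4 | lithium 1-[(2S,3E)-pent-3-en-2-yloxy]prop-1-en-1-olate, methyl cis to O–Li | [Li+].C/C=C(\[O-])O[C@@H](C)/C=C/C | intermediate
5 | trimethylsilyl ketene acetal of 3, methyl cis to OSiMe3 | C/C=C(\O[Si](C)(C)C)O[C@@H](C)/C=C/C | intermediate
6 | trimethylsilyl (2S,3R,4E)-2,3-dimethylhex-4-enoate | C/C=C/[C@@H](C)[C@H](C)C(=O)O[Si](C)(C)C | intermediate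
7 | (2S,3R,4E)-2,3-dimethylhex-4-enoic acid | C/C=C/[C@@H](C)[C@H](C)C(=O)O | intermediate
8 | (2S,3R,4E)-1-(imidazol-1-yl)-2,3-dimethylhex-4-en-1-one | C/C=C/[C@@H](C)[C@H](C)C(=O)n1ccnc1 | intermediate
9 | (2S,3R,4E)-N-methoxy-N,2,3-trimethylhex-4-enamide | C/C=C/[C@@H](C)[C@H](C)C(=O)N(C)OC | intermediate
10 | 5-bromo-1,2,3-trimethoxybenzene | COc1cc(Br)cc(OC)c1OC | starting material
11 | 1-bromo-2-[chloro(methoxy)methyl]-3,4,5-trimethoxybenzene | COC(Cl)c1c(Br)cc(OC)c(OC)c1OC | intermediate
12 | 6-bromo-2,3,4-trimethoxybenzaldehyde | O=Cc1c(Br)cc(OC)c(OC)c1OC | intermediate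
13 | 1-bromo-2-ethenyl-3,4,5-trimethoxybenzene | C=Cc1c(Br)cc(OC)c(OC)c1OC | intermediate
14 | (2-ethenyl-3,4,5-trimethoxyphenyl)lithium | [Li]c1cc(OC)c(OC)c(OC)c1C=C | intermediate
15 | lithium (2S,3R,4E)-1-(2-ethenyl-3,4,5-trimethoxyphenyl)-1-[methoxy(methyl)amino]-2,3-dimethylhex-4-en-1-olate | [Li+].C/C=C/[C@@H](C)[C@H](C)C([O-])(N(C)OC)c1cc(OC)c(OC)c(OC)c1C=C | intermediate
16 | (2S,3R,4E)-1-(2-ethenyl-3,4,5-trimethoxyphenyl)-2,3-dimethylhex-4-en-1-one | C/C=C/[C@@H](C)[C@H](C)C(=O)c1cc(OC)c(OC)c(OC)c1C=C | intermediate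
17 | (6S,7R)-1,2,3-trimethoxy-6,7-dimethyl-6,7-dihydro-5H-benzo[7]annulen-5-one | C1=C[C@@H](C)[C@H](C)C(=O)c2cc(OC)c(OC)c(OC)c12 | intermediate
18 | 2-{[(5R,6S,7R)-1,2,3-trimethoxy-6,7-dimethyl-6,7-dihydro-5H-benzo[7]annulen-5-yl]oxy}-1,3,2-benzodioxaborole | C1=C[C@@H](C)[C@H](C)[C@@H](OB3Oc4ccccc4O3)c2cc(OC)c(OC)c(OC)c12 | intermediate
19 | (5R,6S,7R)-1,2,3-trimethoxy-6,7-dimethyl-6,7-dihydro-5H-benzo[7]annulen-5-ol | C1=C[C@@H](C)[C@H](C)[C@@H](O)c2cc(OC)c(OC)c(OC)c12 | intermediate
20 | (5R,6S,7R)-1,2,3-trimethoxy-6,7-dimethyl-6,7-dihydro-5H-benzo[7]annulen-5-yl acetate | C1=C[C@@H](C)[C@H](C)[C@@H](OC(C)=O)c2cc(OC)c(OC)c(OC)c12 | intermediate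
21 | (5R,6S,7R)-9-formyl-1,2,3-trimethoxy-6,7-dimethyl-6,7,8,9-tetrahydro-5H-benzo[7]annulen-5-yl acetate, both C9 epimers | O=CC1C[C@@H](C)[C@H](C)[C@@H](OC(C)=O)c2cc(OC)c(OC)c(OC)c12 | intermediate
22 | 1,3-dimethoxypropan-2-one | COCC(=O)COC | starting material
23 | sodium (1E)-2,4-dimethoxy-3-oxobut-1-en-1-olate | [Na+].[O-]/C=C(\C(=O)COC)OC | intermediate
24 | (1E)-2,4-dimethoxy-3-oxobut-1-en-1-yl chloro(oxo)acetate | O=C(Cl)C(=O)O/C=C(\C(=O)COC)OC | intermediate
25 | 4-chloro-1,3-dimethoxybut-3-en-2-one, E/Z mixture | ClC=C(OC)C(=O)COC | intermediate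
26 | (5R,6S,7R)-9-(2,4-dimethoxy-3-oxobut-1-en-1-yl)-9-formyl-1,2,3-trimethoxy-6,7-dimethyl-6,7,8,9-tetrahydro-5H-benzo[7]annulen-5-yl acetate, C9 epimers and E/Z isomers | O=CC1(C=C(OC)C(=O)COC)C[C@@H](C)[C@H](C)[C@@H](OC(C)=O)c2cc(OC)c(OC)c(OC)c12 | intermediate
27 | (5R,6S,7R)-6'-hydroxy-1,2,3,3',5'-pentamethoxy-6,7-dimethyl-4'-oxo-5,6,7,8-tetrahydrospiro[benzo[7]annulene-9,1'-cyclohex[2]en]-5-yl acetate, isomer mixture | COC1=CC2(C(O)C(OC)C1=O)C[C@@H](C)[C@H](C)[C@@H](OC(C)=O)c1cc(OC)c(OC)c(OC)c12 | intermediate
28 | (5R,6S,7R)-1,2,3,3',5'-pentamethoxy-6,7-dimethyl-4'-oxo-5,6,7,8-tetrahydrospiro[benzo[7]annulene-9,1'-cyclohexa[2,5]diene]-5-yl acetate (CNP0143674.1) | COC1=CC2(C=C(OC)C1=O)C[C@@H](C)[C@H](C)[C@@H](OC(C)=O)c1cc(OC)c(OC)c(OC)c12 | target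

**Step count and risk**

Total step count: 14. Longest linear sequence: 10 (steps 1–4, 7–11, 14).

Steps most likely to fail:

1. Step 14 (proposed new method). The enolate may be alkenylated at oxygen without funnelling back, intermediate 26 may stall in the geometry that cannot cyclise, or 26 may lose its formyl group by vinylogous retro-Claisen cleavage before the aldol closes. Fallback, setting out from 21 (with 22 as the source of the four-carbon unit) and coming back at 28: α-methylenation of 22 (paraformaldehyde, diisopropylammonium trifluoroacetate, THF, reflux) should give 1,3-dimethoxybut-3-en-2-one F1. A Robinson spiroannulation in the Stork enamine variant (pyrrolidine, toluene, 4 Å MS; then F1; then AcOH/NaOAc/H2O, 60 °C) should give the spiro enone (5R,6S,7R)-1,2,3,3',5'-pentamethoxy-6,7-dimethyl-4'-oxo-5,6,7,8-tetrahydrospiro[benzo[7]annulene-9,1'-cyclohex[2]en]-5-yl acetate F2 as a mixture at C9 and C5'; no alkene geometry is at stake here. Soft enolisation toward C5' (Me3SiOTf, Et3N, CH2Cl2, 0 °C) should give the 4'-trimethylsilyloxy cyclohexa-2',4'-diene F3, and Saegusa–Ito oxidation (Pd(OAc)2, MeCN, 25 °C) should introduce the C5'=C6' double bond and give 28.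

2. Step 11. Formyl delivery to C8 in place of the benzylic C9, or alkene migration and hydrogenation before CO insertion, would erode the yield of 21. Fallback, setting out from 20 and coming back at 21: rhodium-catalysed hydroboration ([Rh(cod)2]BF4, dppb, pinacolborane, THF), which places boron at the benzylic carbon of vinylarenes, should give the C9 pinacol boronate (5R,6S,7R)-1,2,3-trimethoxy-6,7-dimethyl-9-(4,4,5,5-tetramethyl-1,3,2-dioxaborolan-2-yl)-6,7,8,9-tetrahydro-5H-benzo[7]annulen-5-yl acetate F4. Matteson homologation (LiCHCl2, THF, −100 °C; ZnCl2, → 25 °C) should give the α-chloroboronate, the 9-[chloro(4,4,5,5-tetramethyl-1,3,2-dioxaborolan-2-yl)methyl] analogue F5, and oxidation (NaBO3·4H2O, THF/H2O) should release aldehyde 21.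

3. Step 9. Mismatched double stereodifferentiation (the ring's own facial bias opposing the catalyst) or competing borane addition to the styrene could give a poor C5 ratio. Fallback, setting out from 17 and coming back at 20: substrate-controlled reduction with the bulky hydride LiBH(s-Bu)3 (L-Selectride, THF, −78 °C), which should attack anti to the C6 methyl, should give the cis alcohol (5S,6S,7R)-1,2,3-trimethoxy-6,7-dimethyl-6,7-dihydro-5H-benzo[7]annulen-5-ol F6. Mitsunobu esterification with acetic acid (PPh3, DIAD, AcOH, toluene, 0 °C) should then invert C5 and install the acetate in one operation, giving 20.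

**Further compounds**

F1 | step 14 | 1,3-dimethoxybut-3-en-2-one | C=C(OC)C(=O)COC
F2 | step 14 | (5R,6S,7R)-1,2,3,3',5'-pentamethoxy-6,7-dimethyl-4'-oxo-5,6,7,8-tetrahydrospiro[benzo[7]annulene-9,1'-cyclohex[2]en]-5-yl acetate, mixture at C9 and C5' | COC1=CC2(CC(OC)C1=O)C[C@@H](C)[C@H](C)[C@@H](OC(C)=O)c1cc(OC)c(OC)c(OC)c12
F3 | step 14 | (5R,6S,7R)-1,2,3,3',5'-pentamethoxy-6,7-dimethyl-4'-(trimethylsilyloxy)-5,6,7,8-tetrahydrospiro[benzo[7]annulene-9,1'-cyclohexa[2,4]diene]-5-yl acetate | COC1=CC2(CC(OC)=C1O[Si](C)(C)C)C[C@@H](C)[C@H](C)[C@@H](OC(C)=O)c1cc(OC)c(OC)c(OC)c12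
F4 | step 11 | (5R,6S,7R)-1,2,3-trimethoxy-6,7-dimethyl-9-(4,4,5,5-tetramethyl-1,3,2-dioxaborolan-2-yl)-6,7,8,9-tetrahydro-5H-benzo[7]annulen-5-yl acetate, C9 epimers | CC1(C)OB(OC1(C)C)C1C[C@@H](C)[C@H](C)[C@@H](OC(C)=O)c2cc(OC)c(OC)c(OC)c12
F5 | step 11 | (5R,6S,7R)-9-[chloro(4,4,5,5-tetramethyl-1,3,2-dioxaborolan-2-yl)methyl]-1,2,3-trimethoxy-6,7-dimethyl-6,7,8,9-tetrahydro-5H-benzo[7]annulen-5-yl acetate, isomer mixture | CC1(C)OB(OC1(C)C)C(Cl)C1C[C@@H](C)[C@H](C)[C@@H](OC(C)=O)c2cc(OC)c(OC)c(OC)c12
F6 | step 9 | (5S,6S,7R)-1,2,3-trimethoxy-6,7-dimethyl-6,7-dihydro-5H-benzo[7]annulen-5-ol | C1=C[C@@H](C)[C@H](C)[C@H](O)c2cc(OC)c(OC)c(OC)c12
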